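## Structural features

The target is a 2-aryl-3-methoxychroman-4-one, a dihydroflavonol 3-methyl ether. Ring A is a benzene carrying 5-OH, 6-OMe and 7-OMe, fused through C4a/C8a to the pyranone ring C (O1, C2, C3, C4=O). Ring B, a 2',5'-dihydroxy-4'-methoxyphenyl group, is attached at C2. The only stereocentres are the neighbours C2 (aryl) and C3 (OMe); the SMILES reads as (2R,3R), the 2,3-trans arrangement with both substituents equatorial. Base is a threat because C3–H is α to the ketone and O1 is β to it: enolisation followed by E1cB loss of the ring A phenoxide would give an achiral α-methoxychalcone and erase both centres. Acid can ionise C2–O1 because ring B has oxygen donors ortho and para to C2, and the free hydroquinone of ring B is readily oxidised by air to a quinone. The real difficulty is therefore twofold: setting the absolute configuration of the C2/C3 pair with a methyl ether at C3, and releasing the ketone and three phenols (5, 2', 5') beside four methyl ethers only when no base is needed any more. Ring C has O1–C2 and C3–C4 on either side of the C2–C3 unit, so it is the formal adduct of a ring A ortho-quinone methide (O1=C8a–C4a=C4) and a C2=C3 alkene. The 2'-oxygen and 4'-methoxy of ring B make C2 the cation-stabilising end of that alkene, and the key step uses exactly this polarity.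

## Logic of the disconnections

16 ⇒ 15. The two benzyl–O bonds on ring B and the methyl–O bond at C5 are restored. The hydroquinone and the fully free, base-sensitive ketone should exist only in the last flask. The C5 methyl is the one methyl ether that a chelating Lewis acid can reach selectively, because it is peri to the C4 carbonyl. This masks every phenol. The forward step must remove two benzyl groups and one of five methyl groups in one treatment without opening ring C.

15 ⇒ 14. The C4 carbonyl is traced back to C4–H/C4–OMe. A C4 ether is what the ring-forming step delivers, and it keeps the β-aryloxy ketone out of the molecule while the C3 oxygen is manipulated. No enolisable centre remains. The forward step must abstract hydride from C4 and not from C2–H or the benzyl methylene groups.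

14 ⇒ 13 ⇒ 12. The O–CH3 bond at C3 is cut, then the hydrogen on that oxygen is exchanged for acetyl. The ring-forming step needs a weakly donating, participating acyloxy group at C3, so the methyl ether can only be installed afterwards. This leads back to the direct cycloadduct. Both forward steps use base and must therefore come before the ketone exists.

12 ⇒ 2 + 8 + 9 (through 10 and 11). The C3–C4 and O1–C2 bonds are cut. These are the two ring C bonds that flank the C2–C3 unit, and cutting them splits the molecule into a ring A piece and a ring B piece of similar size while removing the ring and all three stereocentres at once. The forward step must control regiochemistry (aryl at C2, acyloxy at C3), the 2,3-trans relationship and the absolute configuration.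

2 ⇒ 1. The bond between the ring A carbon (C4a) and the formyl carbon (C4) is cut. Both positions ortho to the hydroxyl of 1 are equivalent, so a single ortho-formylation suffices and no regiochemical question arises.

8 ⇒ 7 ⇒ 5 (through 6). The enol O–acyl bond is cut, then the C2–C3 bond (flavanone numbering) is cut as a one-carbon homologation of the aldehyde. This reduces the two-carbon side chain to the formyl group of 5. The forward acylation must give the E enol ester.

5 ⇒ 4 ⇒ 3. The aryl–CHO bond and then the two O–benzyl bonds are cut. The position para to the methoxy and ortho to a benzyloxy group is the most activated one in 4, so formylation should go there. The phenols of 3 only need a protecting group that survives acid, base and oxidant until the end.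

## Other disconnections considered

Alternative 1: The cut is C2–C3 together with the C3–O(methyl) bond, with ring C also opened at O1–C2. In the forward step, Rh2(OAc)4 would decompose the ring A diazo ketone A2. The carbene would be intercepted by the one-carbon alcohol to give an oxonium ylide, and this would add to aldehyde 5 in an aldol fashion to give the syn α-methoxy-β-hydroxy ketone A1. Deallylation with Pd(PPh3)4 (zerovalent palladium), Mitsunobu closure of O1–C2 with inversion and deprotection would follow.
- In its favour: C3 arrives with its methyl ether and C4 as the ketone. The acetate-to-methyl exchange and the C4 oxidation of the chosen plan are not needed, so this plan is the better one on redox and protecting-group economy after the key step. Convergence is equal, since both plans join a ring A and a ring B fragment derived from 1 and 5. The total step count should be about the same, with a longest line perhaps one step shorter.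
- Against it: trapping of the ylide competes with a simple 1,2-proton shift (plain O–H insertion) and is favoured by electrophilic aldehydes, whereas 5 is electron-rich and ortho-substituted. Syn/anti and absolute control both depend on an added chiral co-catalyst with no help from the substrate. A1 is prone to retro-aldol cleavage and C3 epimerisation. The Mitsunobu step at a carbinol next to a 2,4,5-trioxygenated ring may ionise, so the inversion is not secure. A2 requires diazomethane or an equivalent.
- Comparison: mechanistically both plans rest on a chiral acid acting on a reactive intermediate, and neither has the advantage there. Structurally the chosen plan is stronger, because it closes ring C in the same step that forms both bonds and relays C2 from C3 through the acetate.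

Alternative 2: The cut removes four bonds of ring A (C5–C4a, C8–C8a, C7–C8, C5–C6). In the forward step, irradiation of diazo ketone A4 would trigger a Wolff rearrangement. The resulting ketene would add [2+2] to siloxyalkyne A5, and four-electron ring opening followed by six-electron ring closure would give phenol A3.
- In its favour: the substitution pattern of ring A is fixed unambiguously by the pericyclic cascade. The 5-OH arrives free and distinguished from O1 (silyl), which is better than the late chelation-controlled demethylation of the chosen plan. The cascade itself is mechanistically more predictable than an untested ion-pair-controlled addition.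
- Against it: the annulation creates no stereocentre. The whole C4–C3–C2 stereotriad must already be present in A5, so the stereochemical problem is only moved into a long acyclic synthesis. Ring A is built from scratch although 1 supplies it in one step. The 5-OH would have to be masked again before O1 is released, or ring closure could occur through either phenol. Ring C closure with inversion at C2 and the C4 oxidation are still required; the C4 oxidation issue is equal in both plans.
- Comparison: on step economy this plan is clearly worse, and on structure it spends its key step on the part of the molecule that is easiest to obtain.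

Alternative 3: The cut is C2–C3 and O1–C8a, so ring C is made before ring A. In the forward step, aldehyde 5 and siloxydiene A7 would combine under Ti(OiPr)4/BINOL to give dihydropyranone A6 with both stereocentres.
- In its favour: catalytic enantioselective hetero-Diels–Alder reactions of aldehydes with siloxydienes are well established, so precedent for absolute control is better than for the chosen key step. C3 carries its methyl ether and C4 is already a ketone, which is also better on redox economy.
- Against it: 5 is a poor heterodienophile, and the 1,2-dioxygenated diene terminus is hindered, so the cis/trans outcome at C2/C3 is uncertain if the reaction turns into a Mukaiyama aldol/cyclisation sequence. Above all, ring A would then have to be annulated onto the C4a=C8a double bond of a vinylogous ester with three oxygen substituents in defined positions. That is a long sequence on a core whose C3 is epimerisable and whose C2–O1 bond is base-labile.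
- Comparison: this plan wins on the certainty of the stereo-defining step and loses on structure, because the hardest carbon framework is postponed to a sensitive late stage. It also loses on step economy, because ring A is commercially available.

Key step: step 6

Remarks on the chemistry (assumptions):
- The sense of induction of the phosphoric acid in step 6 cannot be predicted with confidence. The enantiomer of the acid that leads to 12 is assigned by a first trial.
- 12–14 are drawn as the 3,4-trans (4R) compounds. A C4 epimer with the same C2/C3 configuration may be carried on, because step 9 removes C4 as a stereocentre.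
- In 12–14 the descriptor at C3 is S for the spatial arrangement that becomes 3R in 15 and 16, because C2 outranks an sp3 C4 but not the carbonyl C4.

## Steps

Step 1
Reactants: 1 3,4,5-trimethoxyphenol
Product: 2 6-hydroxy-2,3,4-trimethoxybenzaldehyde
Conditions: MgCl2, Et3N, (CH2O)n, MeCN, reflux; then 1 M aq. HCl
Reagents that add atoms: paraformaldehyde (as formaldehyde), C=O
Why: Casnati–Skattebøl ortho-formylation: the magnesium phenoxide directs formaldehyde to the ortho position and the benzylic alkoxide is oxidised by a second equivalent of formaldehyde; both ortho positions of 1 are equivalent, so only one aldehyde can form.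

Step 2
Reactants: 3 2-methoxybenzene-1,4-diol (2-methoxyhydroquinone)
Product: 4 1,4-bis(benzyloxy)-2-methoxybenzene
Conditions: BnBr, K2CO3, DMF, 60 °C, under N2
Reagents that add atoms: benzyl bromide, BrCc1ccccc1
Why: Williamson ether synthesis on both phenols; nitrogen is used because the hydroquinone anion is oxidisable, and benzyl is chosen because it survives acid, base and DDQ and falls off in the final Lewis acid step.

Step 3
Reactants: 4 1,4-bis(benzyloxy)-2-methoxybenzene
Product: 5 2,5-bis(benzyloxy)-4-methoxybenzaldehyde
Conditions: POCl3, DMF, 0 → 70 °C; then ice-water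
Reagents that add atoms: N,N-dimethylformamide, CN(C)C=O; water, O
Why: Vilsmeier–Haack formylation; the position para to the methoxy and ortho to a benzyloxy group has two activating oxygens, whereas the other free positions are either flanked by two substituents or activated by one oxygen only, as in the formylation of 1,2,4-trialkoxybenzenes.

Step 4
Reactants: 5 2,5-bis(benzyloxy)-4-methoxybenzaldehyde
Product: 7 2-[2,5-bis(benzyloxy)-4-methoxyphenyl]acetaldehyde, via enol ether 6 (not isolated)
Conditions: Ph3P(CH2OMe)Cl, KOtBu, THF, 0 °C → rt; then 2 M aq. HCl, 45 °C
Reagents that add atoms: (methoxymethyl)triphenylphosphonium chloride, COC[P+](c1ccccc1)(c1ccccc1)c1ccccc1.[Cl-]; water, O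
Why: Wittig methoxymethylenation followed in the same flask by acid hydrolysis of the enol ether (one-carbon homologation); the geometry of 6 is irrelevant, the aryl ethers are inert to dilute acid, and the electron-rich arylacetaldehyde is used at once to avoid aldol self-condensation.

Step 5
Reactants: 7 2-[2,5-bis(benzyloxy)-4-methoxyphenyl]acetaldehyde
Product: 8 (E)-2-[2,5-bis(benzyloxy)-4-methoxyphenyl]ethenyl acetate
Conditions: Ac2O, KOAc, 120 °C
Reagents that add atoms: acetic anhydride, CC(=O)OC(C)=O
Why: Enol acetylation of an enolisable aldehyde under equilibrating conditions; the E isomer should dominate because the Z isomer forces the acetoxy group against the ortho-benzyloxy-substituted ring and loses conjugation, and any Z isomer is removed by chromatography.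

Step 6
Reactants: 2 6-hydroxy-2,3,4-trimethoxybenzaldehyde; 8 (E)-2-[2,5-bis(benzyloxy)-4-methoxyphenyl]ethenyl acetate; 9 trimethyl orthoformate
Product: 12 (2R,3S,4R)-2-[2,5-bis(benzyloxy)-4-methoxyphenyl]-4,5,6,7-tetramethoxy-3,4-dihydro-2H-chromen-3-yl acetate, via dimethyl acetal 10 (not isolated), via ortho-quinone methide 11 (not isolated)
Conditions: 3,3'-bis(2,4,6-triisopropylphenyl)-1,1'-binaphthyl-2,2'-diyl hydrogen phosphate (10 mol %, enantiomer chosen for the configuration of 12), 5 Å MS, toluene, −20 °C → rt
Reagents that add atoms: none
Why: Proposed new method: the acid converts 2 and 9 into acetal 10, which ionises to the O-methyl oxocarbenium ion (O-protonated 11) held by the chiral phosphate through the phenol hydrogen bond and ion pairing. The acetoxy-bearing carbon of 8 attacks C4 because the positive charge then develops on the carbon attached to ring B, where the 2'-benzyloxy and 4'-methoxy groups stabilise it far better than the weakly donating acetate oxygen could stabilise the alternative cation, and this fixes the 2-aryl-3-acyloxy regiochemistry. The acetate carbonyl captures the benzylic cation as a trans-4,5-disubstituted 1,3-dioxolan-2-ylium ion and the phenol oxygen O1 opens it at C2 from the opposite side, so ring C closes by a 6-exo-tet O-alkylation that completes a formal inverse-demand hetero-[4+2] addition (a concerted asynchronous addition to the E alkene would give the same result). C4 is set by the phosphate, which leaves one face of the cation open; C3 is set relative to C4 by the approach with ring B endo to the E-configured cation (3,4-trans); C2 is set relative to C3 by the anti opening of the acetoxonium ion, equivalent to retention of the E geometry (2,3-trans). The closest known reaction types are the acid-catalysed three-component chroman synthesis from salicylaldehydes, orthoformates and styrenes, and the chiral-phosphoric-acid-catalysed [4+2] additions of ortho-quinone methides to ortho-hydroxystyrenes and enamides. The step needs regio-, 2,3-trans- and enantioselectivity, which ring B, acetate participation and the catalyst are expected to provide; the sieves take up methanol so that 8 is not transesterified, and the 3,4-cis diastereomer is removed by chromatography because it would carry the opposite C2/C3 pair.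

Step 7
Reactants: 12 (2R,3S,4R)-2-[2,5-bis(benzyloxy)-4-methoxyphenyl]-4,5,6,7-tetramethoxy-3,4-dihydro-2H-chromen-3-yl acetate
Product: 13 (2R,3S,4R)-2-[2,5-bis(benzyloxy)-4-methoxyphenyl]-4,5,6,7-tetramethoxy-3,4-dihydro-2H-chromen-3-ol
Conditions: K2CO3 (cat.), MeOH, 0 °C → rt
Reagents that add atoms: none
Why: Base-catalysed transesterification of a secondary acetate (Zemplén type); no ketone is present yet, so base can neither epimerise C3 nor open ring C, and the benzylic methyl ether at C4 is stable to base.

Step 8
Reactants: 13 (2R,3S,4R)-2-[2,5-bis(benzyloxy)-4-methoxyphenyl]-4,5,6,7-tetramethoxy-3,4-dihydro-2H-chromen-3-ol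
Product: 14 (2R,3S,4R)-2-[2,5-bis(benzyloxy)-4-methoxyphenyl]-3,4,5,6,7-pentamethoxy-3,4-dihydro-2H-chromene
Conditions: NaH, MeI, THF, 0 °C → rt
Reagents that add atoms: iodomethane, CI
Why: Williamson O-methylation of the secondary alkoxide; at this oxidation level neither C2–H nor C4–H is acidic, so the stereocentres are not at risk.

Step 9
Reactants: 14 (2R,3S,4R)-2-[2,5-bis(benzyloxy)-4-methoxyphenyl]-3,4,5,6,7-pentamethoxy-3,4-dihydro-2H-chromene
Product: 15 (2R,3R)-2-[2,5-bis(benzyloxy)-4-methoxyphenyl]-3,5,6,7-tetramethoxy-2,3-dihydro-4H-chromen-4-one
Conditions: DDQ, CH2Cl2/pH 7 phosphate buffer (10:1), 0 °C → rt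
Reagents that add atoms: water, O
Why: DDQ oxidative cleavage of an electron-rich benzylic ether, the reaction type used to remove para-methoxybenzyl ethers: hydride is abstracted from C4, whose cation is stabilised by the methoxy oxygen and by O1, 5-OMe and 7-OMe of ring A, then water adds and methanol is lost to give the ketone; C2 and C3 are untouched and the C4 stereocentre disappears.

Step 10
Reactants: 15 (2R,3R)-2-[2,5-bis(benzyloxy)-4-methoxyphenyl]-3,5,6,7-tetramethoxy-2,3-dihydro-4H-chromen-4-one
Product: 16 (2R,3R)-2-(2,5-dihydroxy-4-methoxyphenyl)-5-hydroxy-3,6,7-trimethoxy-2,3-dihydro-4H-chromen-4-one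
Conditions: BCl3, C6HMe5, CH2Cl2, −78 → 0 °C; then MeOH, degassed H2O
Reagents that add atoms: none
Why: BCl3 cleaves aryl benzyl ethers at low temperature with pentamethylbenzene as benzyl cation trap (a known debenzylation) and, on warming, the methyl ether peri to the C4 carbonyl through a six-membered boron chelate (the known chelation-controlled 5-O-demethylation of flavonoids); the other methyl ethers lack this chelate, and the absence of base avoids E1cB ring opening and C3 epimerisation, so one treatment replaces a separate demethylation and hydrogenolysis that would not be orthogonal.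

## Compound list

1 | 3,4,5-trimethoxyphenol | COc1cc(O)cc(OC)c1OC | starting material
2 | 6-hydroxy-2,3,4-trimethoxybenzaldehyde | COc1cc(O)c(C=O)c(OC)c1OC | intermediate
3 | 2-methoxybenzene-1,4-diol (2-methoxyhydroquinone) | COc1cc(O)ccc1O | starting material
4 | 1,4-bis(benzyloxy)-2-methoxybenzene | COc1cc(OCc2ccccc2)ccc1OCc1ccccc1 | intermediate
5 | 2,5-bis(benzyloxy)-4-methoxybenzaldehyde | COc1cc(OCc2ccccc2)c(C=O)cc1OCc1ccccc1 | intermediate
6 | 1,4-bis(benzyloxy)-2-methoxy-5-(2-methoxyethenyl)benzene (E/Z mixture, not isolated) | COC=Cc1cc(OCc2ccccc2)c(OC)cc1OCc1ccccc1 | intermediate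
7 | 2-[2,5-bis(benzyloxy)-4-methoxyphenyl]acetaldehyde | O=CCc1cc(OCc2ccccc2)c(OC)cc1OCc1ccccc1 | intermediate
8 | (E)-2-[2,5-bis(benzyloxy)-4-methoxyphenyl]ethenyl acetate | CC(=O)O/C=C/c1cc(OCc2ccccc2)c(OC)cc1OCc1ccccc1 | intermediate
9 | trimethyl orthoformate | COC(OC)OC | starting material
10 | 2-(dimethoxymethyl)-3,4,5-trimethoxyphenol (not isolated) | COC(OC)c1c(O)cc(OC)c(OC)c1OC | intermediate
11 | (6E)-3,4,5-trimethoxy-6-(methoxymethylidene)cyclohexa-2,4-dien-1-one (not isolated; reacts as its O-protonated form, the O-methyl oxocarbenium phosphate ion pair) | CO/C=C1/C(=O)C=C(OC)C(OC)=C1OC | intermediate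
12 | (2R,3S,4R)-2-[2,5-bis(benzyloxy)-4-methoxyphenyl]-4,5,6,7-tetramethoxy-3,4-dihydro-2H-chromen-3-yl acetate | COc1cc2O[C@H](c3cc(OCc4ccccc4)c(OC)cc3OCc3ccccc3)[C@@H](OC(C)=O)[C@H](OC)c2c(OC)c1OC | intermediate
13 | (2R,3S,4R)-2-[2,5-bis(benzyloxy)-4-methoxyphenyl]-4,5,6,7-tetramethoxy-3,4-dihydro-2H-chromen-3-ol | COc1cc2O[C@H](c3cc(OCc4ccccc4)c(OC)cc3OCc3ccccc3)[C@@H](O)[C@H](OC)c2c(OC)c1OC | intermediate
14 | (2R,3S,4R)-2-[2,5-bis(benzyloxy)-4-methoxyphenyl]-3,4,5,6,7-pentamethoxy-3,4-dihydro-2H-chromene | COc1cc2O[C@H](c3cc(OCc4ccccc4)c(OC)cc3OCc3ccccc3)[C@@H](OC)[C@H](OC)c2c(OC)c1OC | intermediate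
15 | (2R,3R)-2-[2,5-bis(benzyloxy)-4-methoxyphenyl]-3,5,6,7-tetramethoxy-2,3-dihydro-4H-chromen-4-one | COc1cc2O[C@H](c3cc(OCc4ccccc4)c(OC)cc3OCc3ccccc3)[C@@H](OC)C(=O)c2c(OC)c1OC | intermediate
16 | (2R,3R)-2-(2,5-dihydroxy-4-methoxyphenyl)-5-hydroxy-3,6,7-trimethoxy-2,3-dihydro-4H-chromen-4-one | COc1cc(O)c([C@H]2Oc3cc(OC)c(OC)c(O)c3C(=O)[C@@H]2OC)cc1O | target

## Step count and least certain steps

Total step count: 10. Longest linear sequence: 9 steps (3 → 4 → 5 → 7 → 8 → 12 → 13 → 14 → 15 → 16); the ring A branch contributes one step before the junction.

Step 6 (key step, proposed new method). The most likely failure is poor enantiofacial discrimination. The enol acetate has no hydrogen-bond donor, so the phosphate organises only the cation. An unselective 3,4-relationship would also translate into lost enantiopurity at C3 once C4 is erased. Methanol set free in the flask may in addition transesterify 8 to an enol ether that adds with the opposite regiochemistry, and the cation may be captured by the electron-rich arenes. The fallback uses known chemistry only, sets out from 1 and 5 and comes back to the route at 15: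
- Friedel–Crafts acetylation of 1 (AcOH, BF3·OEt2, 90 °C) should give 1-(6-hydroxy-2,3,4-trimethoxyphenyl)ethan-1-one F1.
- O-Alkylation (NaH, MOMCl, DMF) gives 1-[6-(methoxymethoxy)-2,3,4-trimethoxyphenyl]ethan-1-one F2.
- Claisen–Schmidt condensation with 5 (KOH, EtOH) gives (E)-3-[2,5-bis(benzyloxy)-4-methoxyphenyl]-1-[6-(methoxymethoxy)-2,3,4-trimethoxyphenyl]prop-2-en-1-one F3.
- Juliá–Colonna epoxidation (poly-L-leucine, urea–H2O2, DBU, THF) is expected, by analogy with simple chalcones, to give [(2R,3S)-3-[2,5-bis(benzyloxy)-4-methoxyphenyl]oxiran-2-yl][6-(methoxymethoxy)-2,3,4-trimethoxyphenyl]methanone F4.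
- HCl in MeOH removes the methoxymethyl group, and the freed phenol opens the epoxide at the benzylic carbon with inversion, closing ring C to (2R,3R)-2-[2,5-bis(benzyloxy)-4-methoxyphenyl]-3-hydroxy-5,6,7-trimethoxy-2,3-dihydro-4H-chromen-4-one F5.
- Purdie methylation (MeI, Ag2O, CH2Cl2), which avoids strong base, gives 15.

This path gives up the convergent cycloaddition and is longer, but every step is a standard operation of dihydroflavonol synthesis.

Step 5. The most likely failure is incomplete E selectivity of the enol acetylation, together with aldol self-condensation of the sensitive aldehyde 7 in hot basic medium. A Z isomer would react through a different ion-pair geometry in step 6. The fallback sets out from 5 and comes back at 8, building the E alkene stereospecifically instead of by enolisation: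
- Seyferth–Gilbert homologation with the Ohira–Bestmann reagent (K2CO3, MeOH) gives 1,4-bis(benzyloxy)-2-ethynyl-5-methoxybenzene F6.
- syn-Hydroboration with pinacolborane (cat. Cp2Zr(H)Cl) gives 2-[(E)-2-[2,5-bis(benzyloxy)-4-methoxyphenyl]ethenyl]-4,4,5,5-tetramethyl-1,3,2-dioxaborolane F7.
- KHF2 in aqueous MeOH gives potassium [(E)-2-[2,5-bis(benzyloxy)-4-methoxyphenyl]ethenyl]trifluoroborate F8.
- Copper-catalysed oxidative C–O coupling with acetic acid (CuBr, DMAP, O2, 4 Å MS; Chan–Lam type) should give 8 with retention of the alkene geometry.

Step 9. The most likely failure is loss of site selectivity in the hydride abstraction. C2–H is activated by O1 and by ring B, and the product could be dehydrogenated further across C2–C3. The fallback sets out from 14 and comes back at 15, replacing oxidation of the ether by solvolysis and alcohol oxidation. Acid-catalysed hydrolysis of the ionisable benzylic methyl ether (cat. TsOH, THF/H2O, 40 °C) should give (2R,3S)-2-[2,5-bis(benzyloxy)-4-methoxyphenyl]-3,5,6,7-tetramethoxy-3,4-dihydro-2H-chromen-4-ol F9 as a mixture of C4 epimers. Dess–Martin oxidation (CH2Cl2, rt) of this alcohol gives 15.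

Step 10. The most likely failure is over-reaction of the Lewis acid. This could be cleavage of a second methyl ether next to a boron-bound oxygen (6-OMe or 4'-OMe), or ionisation of C2–O1 assisted by the freed 2'-oxygen, with erosion at C2. The fallback sets out from 15 and comes back at 16, separating the two deprotections. Hydrogenolysis (H2, Pd(OH)2/C, EtOAc, rt) should give (2R,3R)-2-(2,5-dihydroxy-4-methoxyphenyl)-3,5,6,7-tetramethoxy-2,3-dihydro-4H-chromen-4-one F10. Chelation-controlled demethylation of the 5-O-methyl group alone (AlCl3, MeCN, rt) then gives 16.

## Further compounds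

F1 | step 6 | 1-(6-hydroxy-2,3,4-trimethoxyphenyl)ethan-1-one | CC(=O)c1c(O)cc(OC)c(OC)c1OC
F2 | step 6 | 1-[6-(methoxymethoxy)-2,3,4-trimethoxyphenyl]ethan-1-one | COCOc1cc(OC)c(OC)c(OC)c1C(C)=O
F3 | step 6 | (E)-3-[2,5-bis(benzyloxy)-4-methoxyphenyl]-1-[6-(methoxymethoxy)-2,3,4-trimethoxyphenyl]prop-2-en-1-one | COCOc1cc(OC)c(OC)c(OC)c1C(=O)/C=C/c1cc(OCc2ccccc2)c(OC)cc1OCc1ccccc1
F4 | step 6 | [(2R,3S)-3-[2,5-bis(benzyloxy)-4-methoxyphenyl]oxiran-2-yl][6-(methoxymethoxy)-2,3,4-trimethoxyphenyl]methanone | COCOc1cc(OC)c(OC)c(OC)c1C(=O)[C@@H]1O[C@H]1c1cc(OCc2ccccc2)c(OC)cc1OCc1ccccc1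
F5 | step 6 | (2R,3R)-2-[2,5-bis(benzyloxy)-4-methoxyphenyl]-3-hydroxy-5,6,7-trimethoxy-2,3-dihydro-4H-chromen-4-one | COc1cc2O[C@H](c3cc(OCc4ccccc4)c(OC)cc3OCc3ccccc3)[C@@H](O)C(=O)c2c(OC)c1OC
F6 | step 5 | 1,4-bis(benzyloxy)-2-ethynyl-5-methoxybenzene | C#Cc1cc(OCc2ccccc2)c(OC)cc1OCc1ccccc1
F7 | step 5 | 2-[(E)-2-[2,5-bis(benzyloxy)-4-methoxyphenyl]ethenyl]-4,4,5,5-tetramethyl-1,3,2-dioxaborolane | CC1(C)OB(/C=C/c2cc(OCc3ccccc3)c(OC)cc2OCc2ccccc2)OC1(C)C
F8 | step 5 | potassium [(E)-2-[2,5-bis(benzyloxy)-4-methoxyphenyl]ethenyl]trifluoroborate | [K+].F[B-](F)(F)/C=C/c1cc(OCc2ccccc2)c(OC)cc1OCc1ccccc1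
F9 | step 9 | (2R,3S)-2-[2,5-bis(benzyloxy)-4-methoxyphenyl]-3,5,6,7-tetramethoxy-3,4-dihydro-2H-chromen-4-ol (C4 epimers) | COc1cc2O[C@H](c3cc(OCc4ccccc4)c(OC)cc3OCc3ccccc3)[C@@H](OC)C(O)c2c(OC)c1OC
F10 | step 10 | (2R,3R)-2-(2,5-dihydroxy-4-methoxyphenyl)-3,5,6,7-tetramethoxy-2,3-dihydro-4H-chromen-4-one | COc1cc(O)c([C@H]2Oc3cc(OC)c(OC)c(OC)c3C(=O)[C@@H]2OC)cc1O
A1 | alternative 1 | (2R,3S)-1-[2-(allyloxy)-4,5,6-trimethoxyphenyl]-3-[2,5-bis(benzyloxy)-4-methoxyphenyl]-3-hydroxy-2-methoxypropan-1-one (syn) | C=CCOc1cc(OC)c(OC)c(OC)c1C(=O)[C@H](OC)[C@@H](O)c1cc(OCc2ccccc2)c(OC)cc1OCc1ccccc1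
A2 | alternative 1 | 1-[2-(allyloxy)-4,5,6-trimethoxyphenyl]-2-diazoethan-1-one | C=CCOc1cc(OC)c(OC)c(OC)c1C(=O)C=[N+]=[N-]
A3 | alternative 2 | 2-[(1R,2R,3S)-3-acetoxy-3-[2,5-bis(benzyloxy)-4-methoxyphenyl]-1-(tert-butyldimethylsilyloxy)-2-methoxypropyl]-5,6-dimethoxy-3-(triisopropylsilyloxy)phenol | COc1cc(O[Si](C(C)C)(C(C)C)C(C)C)c([C@@H](O[Si](C)(C)C(C)(C)C)[C@H](OC)[C@@H](OC(C)=O)c2cc(OCc3ccccc3)c(OC)cc2OCc2ccccc2)c(O)c1OC
A4 | alternative 2 | (3Z)-1-diazo-3,4-dimethoxybut-3-en-2-one | CO/C=C(\OC)C(=O)C=[N+]=[N-]
A5 | alternative 2 | (1S,2R,3R)-1-[2,5-bis(benzyloxy)-4-methoxyphenyl]-3-(tert-butyldimethylsilyloxy)-2-methoxy-5-(triisopropylsilyloxy)pent-4-yn-1-yl acetate | CC(C)[Si](OC#C[C@@H](O[Si](C)(C)C(C)(C)C)[C@H](OC)[C@@H](OC(C)=O)c1cc(OCc2ccccc2)c(OC)cc1OCc1ccccc1)(C(C)C)C(C)C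
A6 | alternative 3 | (2R,3R)-2-[2,5-bis(benzyloxy)-4-methoxyphenyl]-3-methoxy-2,3-dihydro-4H-pyran-4-one | COc1cc(OCc2ccccc2)c([C@H]2OC=CC(=O)[C@@H]2OC)cc1OCc1ccccc1
A7 | alternative 3 | (1Z,3E)-4-ethoxy-1-methoxy-2-(trimethylsilyloxy)buta-1,3-diene | CCO/C=C/C(O[Si](C)(C)C)=C/OC
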